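(The numbers in the tables were generated by integration from invented constants; the scatter is artificial.)

The ratio I started from was Q in the winter run over Q in the autumn run at 1.50 h, which is 4.41 for a ratio of J charges of 2.06. So Q climbed as a power of J, and the earliest readings lag, as winter's 4.4% at 0.500 h against 26.0% at 1.50 h shows, so I took it that something stands between G and Q. I took that power as a count and called it the toll, 2.06 equiv: the equivalents of J that each G pays on its way to the stage that gives Q.

| flask | G | J | remark | time |
|---|---|---|---|---|
| noon | 0.30 M | 0.98 equiv | run made earlier |  |
| autumn | 0.30 M | 1.8 equiv | run made earlier |  |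
| winter | 0.30 M | 3.7 equiv | run made earlier |  |
| amber | 0.30 M | 1.00 equiv |  | 12 h |
| violet | 0.30 M | 2.00 equiv |  | 12 h |
| grey | 0.30 M | 4.00 equiv |  | 12 h |

- noon (time / h: Q / %): 0.500: 0; 0.833: 1.5; 1.50: 1.7; 3.00: 2.9; 6.00: 5.0
- autumn (time / h: Q / %): 0.500: 1.0; 1.50: 5.9; 3.00: 11.7; 4.00: 13.9; 6.00: 15.8
- winter (time / h: Q / %): 0.500: 4.4; 0.833: 11.2; 1.50: 26.0; 3.00: 47.5; 6.00: 67.5

(standard deviation of a reading: 0.5 percentage points)

- "hardly changes" means that all values lie within two and a half points (for a concentration: within two and a half percent of the largest)

- [Q] at the end for amber, violet, grey, in this order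
- the course of these numbers from the first flask to the last (falls, then rises / hardly changes / falls all the way / rises, then falls / rises all the way)

I treated the toll steps as fast and reckoned with the J they leave free, the charge less the toll. Autumn's 1.8 equiv lies under the toll, which fitted its slowing near 15.8%. Violet's charge stands level with the toll and amber's lies under it, so I expected both flasks to slow as autumn did. Grey keeps 1.94 equiv free, more than the one J I allowed for each Q, so I let grey continue as winter did. Winter's shortfall in Q shrank by a factor 0.619 per 3.00 h, and carried on to 12 h this gave me 0.263 M for grey.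

The weak link was the toll, read from one pair of readings, so I reforged it from the autumn and noon readings at 1.50 h. They give a power of 2.05, though noon's small reading carries a scatter of 0.5 percentage points, and the toll stood.

The forecast gave 0.025 M, 0.075 M and 0.26 M, with a course that rises all the way. It held that the “autumn run stalls well before G or J runs out”, where I read the same stall as J spent on the toll.

The flasks gave 0.0123 M, 0.0729 M and 0.245 M, a course that rises all the way, and the forecast's amber stood at twice the flask's value.

    J + D → Q (k = 0.761 M⁻¹ h⁻¹)
    J → L (k = 0.0105 h⁻¹)
    J + Z → D (k = 3.72 M⁻¹ h⁻¹)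
    D → E (k = 0.0748 h⁻¹)
    G + J → Z (k = 1.94 M⁻¹ h⁻¹)

The toll appears here as two steps, G + J and J + Z, with the J of Q behind them. Grey's free 1.94 equiv, less the J paid for its Q at 12.0 h, leaves 1.12 equiv on this reckoning, and grey held 1.01 equiv. Amber stood 1.06 equiv short of the toll, with J as the limiting reagent, down to 0.0802% of its charge at 12.0 h and Q at 4.10%. With the consumption of J taken away, amber's Q reaches 0.209 M instead of 0.0123 M.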